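## Retrosynthetic overview

- Structural feature: rings A and B are identical 5-alkylresorcinols. With the chain-bearing carbon as C1', the sequence C3'–C4'–C5'–C6' reads C(O)–CH–C(O)–CH, the four-carbon 1,3-dioxygenated unit of an acetoacetate-derived ketene-acetal diene. C1' and C2' are the β- and α-carbons of an alk-2-ynoate whose ester is later removed from C2'.
- Last disconnections: the two O–CH3 bonds and the two C2'–CO2 bonds lead back to dimethyl 6,6'-(tetradecane-1,14-diyl)bis(2-hydroxy-4-methoxybenzoate).
- Key disconnection: C1'–C6' and C2'–C3' in both rings (four C–C bonds) lead back to one molecule of dimethyl icosa-2,18-diynedioate and two molecules of 1,3-dimethoxy-1-(trimethylsilyloxy)buta-1,3-diene. Rings A and B form together in one operation by [4+2] addition and loss of methanol.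
- The bis-ynoate comes from octadeca-1,17-diyne, made from 1,14-dibromotetradecane and acetylide, with methyl chloroformate supplying the ester carbons. The diene comes from methyl (E)-3-methoxybut-2-enoate.

Key step: step 4

Remark on the chemistry: the two chain ends are taken to react alike in every twofold step, so each of steps 1, 2 and 4 consumes two molecules of the partner (acetylide, chloroformate, diene) per molecule of the chain compound, and half-reacted species are not listed separately; the ketene-acetal geometry of the diene is drawn as one isomer and is immaterial, because that carbon ends as an aromatic C–O carbon.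

## Route

Step 1
Reactants: 1 1,14-dibromotetradecane; 2 lithium acetylide–ethylenediamine complex, LiC≡CH·H2NCH2CH2NH2 (two molecules react)
Product: 3 octadeca-1,17-diyne
Conditions: LiC≡CH·H2NCH2CH2NH2 (3 equiv), DMSO–THF, 10 °C → rt
Reagents that add atoms: lithium acetylide–ethylenediamine complex 2, [Li+].[C-]#C.NCCN
Why: Twofold SN2 alkylation of acetylide at unhindered primary bromides, for which the dipolar aprotic medium makes the complexed acetylide nucleophilic enough at room temperature to keep elimination and triple-bond migration minor.

Step 2
Reactants: 3 octadeca-1,17-diyne; 4 methyl chloroformate (two molecules react)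
Product: 6 dimethyl icosa-2,18-diynedioate, via dilithium octadeca-1,17-diyne-1,18-diide 5 (not isolated)
Conditions: n-BuLi (2.2 equiv), THF, −78 → 0 °C; then ClCO2Me (3 equiv), −78 °C → rt
Reagents that add atoms: methyl chloroformate 4, COC(=O)Cl
Why: Deprotonation of both terminal alkynes and C-acylation of the lithium acetylides by addition–elimination at the chloroformate is the standard alk-2-ynoate synthesis, and excess chloroformate at low temperature should keep acetylide from adding to the product.

Step 3
Reactants: 7 methyl (E)-3-methoxybut-2-enoate; 8 chlorotrimethylsilane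
Product: 10 (1Z)-1,3-dimethoxy-1-(trimethylsilyloxy)buta-1,3-diene, via lithium 1,3-dimethoxybuta-1,3-dien-1-olate 9 (not isolated)
Conditions: LiN(iPr)2 (commercial solution, 1.1 equiv), THF, −78 °C; then Me3SiCl, −78 °C → rt; pentane, filtration under Ar, bulb-to-bulb distillation, used fresh
Reagents that add atoms: chlorotrimethylsilane 8, C[Si](C)(C)Cl
Why: Kinetic γ-deprotonation of the β-methoxy enoate gives the extended dienolate, which the oxophilic silyl chloride should trap on oxygen (silyl ketene acetal formation) to give the 1,1,3-trioxygenated diene.

Step 4
Reactants: 6 dimethyl icosa-2,18-diynedioate; 10 (1Z)-1,3-dimethoxy-1-(trimethylsilyloxy)buta-1,3-diene (two molecules react, one at each ynoate)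
Product: 13 dimethyl 6,6'-(tetradecane-1,14-diyl)bis(2-hydroxy-4-methoxybenzoate), via twofold cyclohexa-1,4-diene cycloadduct 11 (not isolated), via bis(trimethylsilyl ether) 12 (not isolated)
Conditions: 10 (6 equiv, two portions), xylenes (minimal) or neat, sealed tube, 130 °C, 48–72 h; then 1 M HCl–THF, rt
Reagents that add atoms: (1Z)-1,3-dimethoxy-1-(trimethylsilyloxy)buta-1,3-diene 10 (second molecule), C=C(OC)/C=C(/OC)O[Si](C)(C)C
Why: Each of the two ynoate units should take up one molecule of 10 in a thermal, asynchronous normal-demand Diels–Alder addition, in which the CH2 terminus of the diene (C4, the carbon of largest HOMO coefficient) bonds to the chain-bearing β-carbon of the ynoate and the ketene-acetal carbon (C1) bonds to the ester-bearing α-carbon, so that two molecules of 10 and one of 6 give the twofold cyclohexa-1,4-diene 11. Each acetal carbon of 11 then ionizes with loss of methoxide, the ring CH2 gives up a proton, and the aryl silyl ether 12 so formed is hydrolysed by the acidic work-up to the intramolecularly hydrogen-bonded salicylate 13. The closest known reaction type is the Diels–Alder/aromatization of 1,1,3-trioxygenated buta-1,3-dienes with acetylenic esters to give resorcylates. Rings A and B are closed alike, each by an intermolecular [4+2] cycloaddition that forms C1'–C6' and C2'–C3', followed by 1,4-elimination of methanol. No stereocentre has to be controlled, since the acetal carbons of 11 become planar aromatic carbons and the ketene-acetal geometry of 10 is lost with them. The one selectivity required is regiochemical and rests on the matched polarization of the reacting pair (nucleophilic C4 of the diene, electrophilic β-carbon of the ynoate); the (CH2)14 chain insulates the two ynoates from each other, so that an excess of diene and prolonged heating, needed because a β-alkyl ynoate is a slower dienophile than a propiolate, should bring both ends to reaction.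

Step 5
Reactants: 13 dimethyl 6,6'-(tetradecane-1,14-diyl)bis(2-hydroxy-4-methoxybenzoate)
Product: 15 5,5'-(tetradecane-1,14-diyl)bis(3-methoxyphenol), via diacid 14 (not isolated)
Conditions: KOH (excess), EtOH–H2O, reflux; then aq. HCl to pH 1, dioxane, 100 °C
Reagents that add atoms: none
Why: Ester saponification under forcing conditions (the ester is flanked by two ortho substituents) followed by protodecarboxylation of the electron-rich salicylic acid, whose carboxyl-bearing carbon is ortho to OH and para to OMe and is therefore readily ipso-protonated with loss of CO2 on heating in acid.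

Step 6
Reactants: 15 5,5'-(tetradecane-1,14-diyl)bis(3-methoxyphenol)
Product: 16 bisnorstriatol, 5,5'-(tetradecane-1,14-diyl)bis(benzene-1,3-diol)
Conditions: BBr3 (excess), CH2Cl2, −78 °C → rt; then H2O
Reagents that add atoms: none
Why: Lewis-acid cleavage of aryl methyl ethers, in which BBr3 complexes each methoxy oxygen and bromide attacks the methyl group (SN2), the aryl borates being hydrolysed on work-up; nothing else in the molecule is acid-sensitive.

## Compound list

1 | 1,14-dibromotetradecane | BrCCCCCCCCCCCCCCBr | starting material
2 | lithium acetylide–ethylenediamine complex | [Li+].[C-]#C.NCCN | starting material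
3 | octadeca-1,17-diyne | C#CCCCCCCCCCCCCCCC#C | intermediate
4 | methyl chloroformate | COC(=O)Cl | starting material
5 | dilithium octadeca-1,17-diyne-1,18-diide (not isolated) | [Li]C#CCCCCCCCCCCCCCCC#C[Li] | intermediate
6 | dimethyl icosa-2,18-diynedioate | COC(=O)C#CCCCCCCCCCCCCCCC#CC(=O)OC | intermediate
7 | methyl (E)-3-methoxybut-2-enoate | CO/C(C)=C/C(=O)OC | starting material
8 | chlorotrimethylsilane | C[Si](C)(C)Cl | starting material
9 | lithium 1,3-dimethoxybuta-1,3-dien-1-olate, O–Li cis to C3 (not isolated) | C=C(OC)/C=C(/OC)[O-].[Li+] | intermediate
10 | (1Z)-1,3-dimethoxy-1-(trimethylsilyloxy)buta-1,3-diene, OSiMe3 cis to C3 | C=C(OC)/C=C(/OC)O[Si](C)(C)C | intermediate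
11 | dimethyl 2,2'-(tetradecane-1,14-diyl)bis[4,6-dimethoxy-6-(trimethylsilyloxy)cyclohexa-1,4-diene-1-carboxylate], mixture of diastereomers at the two acetal carbons (not isolated) | COC(=O)C1=C(CCCCCCCCCCCCCCC2=C(C(=O)OC)C(OC)(O[Si](C)(C)C)C=C(OC)C2)CC(OC)=CC1(OC)O[Si](C)(C)C | intermediate
12 | dimethyl 6,6'-(tetradecane-1,14-diyl)bis[4-methoxy-2-(trimethylsilyloxy)benzoate] (not isolated) | COC(=O)c1c(O[Si](C)(C)C)cc(OC)cc1CCCCCCCCCCCCCCc1cc(OC)cc(O[Si](C)(C)C)c1C(=O)OC | intermediate
13 | dimethyl 6,6'-(tetradecane-1,14-diyl)bis(2-hydroxy-4-methoxybenzoate) | COC(=O)c1c(O)cc(OC)cc1CCCCCCCCCCCCCCc1cc(OC)cc(O)c1C(=O)OC | intermediate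
14 | 6,6'-(tetradecane-1,14-diyl)bis(2-hydroxy-4-methoxybenzoic acid) (not isolated) | OC(=O)c1c(O)cc(OC)cc1CCCCCCCCCCCCCCc1cc(OC)cc(O)c1C(=O)O | intermediate
15 | 5,5'-(tetradecane-1,14-diyl)bis(3-methoxyphenol) | COc1cc(O)cc(CCCCCCCCCCCCCCc2cc(O)cc(OC)c2)c1 | intermediate
16 | bisnorstriatol, 5,5'-(tetradecane-1,14-diyl)bis(benzene-1,3-diol) | Oc1cc(O)cc(CCCCCCCCCCCCCCc2cc(O)cc(O)c2)c1 | target

## Step count and risks

Total step count: 6.
Longest linear sequence: 5 steps (1 → 3 → 6 → 13 → 15 → 16; steps 1, 2, 4, 5, 6). The diene 10 is made in one step on a side branch.

Steps most likely to fail: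

1. Step 4 (key step). The second cycloaddition may lag behind the first while the diene is consumed by thermal oligomerization and adventitious hydrolysis, so that the annulation stops after one ring. Aromatization may also take the other course in part, by loss of trimethylsilanol instead of methanol, which leaves a methyl ether at the 2-position; the fallback given for step 5 should still carry such material to the target.
 Fallback, setting out from 6 and returning at target 16: the rings are built by an anionic Michael–Dieckmann annulation instead of a cycloaddition. Dimethyl 3-oxopentanedioate is converted with NaH in THF into sodium 1,5-dimethoxy-1,5-dioxopent-2-en-3-olate F1. Through its C2, one molecule of F1 should add to the β-carbon of each ynoate of 6 (rt → reflux) to give the bis-Michael adduct tetramethyl 2,2'-(1,20-dimethoxy-1,20-dioxoicosa-2,18-diene-3,18-diyl)bis(3-oxopentanedioate) F2, whose alkene geometry equilibrates through the extended enolate. The remaining active methylene of each oxoglutarate unit then closes on the former ynoate ester with loss of methanol, and enolization should give tetramethyl 6,6'-(tetradecane-1,14-diyl)bis(2,4-dihydroxybenzene-1,3-dicarboxylate) F3. Aqueous NaOH at reflux, then acidification and heating, should saponify the four esters to 6,6'-(tetradecane-1,14-diyl)bis(2,4-dihydroxybenzene-1,3-dicarboxylic acid) F4. Every carboxyl of F4 is ortho or para to a hydroxyl, so it should decarboxylate directly to 16, bypassing 13 and 15.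

2. Step 5. Hydrolysis of the doubly ortho-flanked ester, which sits on a phenoxide under the basic conditions, may stop short on one or both rings, and the decarboxylation of the 4-O-methylated acid may be incomplete at 100 °C.
 Fallback, setting out from 13 and returning at target 16: 48% aqueous HBr in AcOH at reflux. Here the ester is cleaved at the O–methyl bond (bromide attack on the protonated ester, a path that does not feel the crowding at the acyl carbon), the acid is protodecarboxylated in the strongly acidic medium, and the aryl methyl ethers are cleaved in the same operation. The material is expected to pass through 14 and 15 in the flask, and no compound outside the compound list is formed (F0).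

3. Step 1. E2 elimination and base-induced migration of the triple bond may compete with substitution, and the second displacement may be slowed by the poor solubility of the C14 dibromide in DMSO. The resulting enyne and internal-alkyne impurities are hard to separate from the non-polar diyne.
 Fallback, setting out from 1 and returning at 6: the three-carbon ynoate unit is introduced directly. Propiolic acid is doubly deprotonated with LiN(iPr)2 (2 equiv) in THF–DMPU at −78 °C to lithium 3-lithioprop-2-ynoate F5, a weaker base than acetylide. Two molecules of F5 should alkylate at their acetylide carbons with the two bromides of 1 (−78 °C → rt) to give icosa-2,18-diynedioic acid F6, which is purified by acid–base extraction. Fischer esterification (MeOH, cat. H2SO4, reflux) should then give 6, bypassing 3 and 5.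

## Further compounds

F1 | step 4 | sodium 1,5-dimethoxy-1,5-dioxopent-2-en-3-olate | COC(=O)C=C([O-])CC(=O)OC.[Na+]
F2 | step 4 | tetramethyl 2,2'-(1,20-dimethoxy-1,20-dioxoicosa-2,18-diene-3,18-diyl)bis(3-oxopentanedioate), alkene geometry not fixed | COC(=O)C=C(CCCCCCCCCCCCCCC(=CC(=O)OC)C(C(=O)OC)C(=O)CC(=O)OC)C(C(=O)OC)C(=O)CC(=O)OC
F3 | step 4 | tetramethyl 6,6'-(tetradecane-1,14-diyl)bis(2,4-dihydroxybenzene-1,3-dicarboxylate) | COC(=O)c1c(O)c(C(=O)OC)c(O)cc1CCCCCCCCCCCCCCc1cc(O)c(C(=O)OC)c(O)c1C(=O)OC
F4 | step 4 | 6,6'-(tetradecane-1,14-diyl)bis(2,4-dihydroxybenzene-1,3-dicarboxylic acid) | OC(=O)c1c(O)c(C(=O)O)c(O)cc1CCCCCCCCCCCCCCc1cc(O)c(C(=O)O)c(O)c1C(=O)O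
F0 | step 5 | none | none
F5 | step 1 | lithium 3-lithioprop-2-ynoate | [Li]C#CC(=O)[O-].[Li+]
F6 | step 1 | icosa-2,18-diynedioic acid | OC(=O)C#CCCCCCCCCCCCCCCC#CC(=O)O
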